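The plan cuts the C6–C7 bond of ring A. Because C7 is the carbon next to the C8 ketone and C6 is a carbonyl carbon, ring A (C4a, C5, C6, C7, C8, C8a) has an isomer in which C6 is attached to the oxygen of the C8 enol and not to C7: a six-membered enol lactone. A chiral isothiourea is asked to open that achiral lactone at C6 and deliver the acyl group to carbon, which forms C6–C7, closes ring A and sets the C7 stereocentre at once. The precursor is a 3-heptylpyrano[3,4-c]pyran-6-one bearing an E-configured 1-silyloxyethylidene group at C8, built from a 3-acyl-4-pyranone and Meldrum's acid.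

Key step: step 8

Remarks on the chemistry (assumptions):
- Isochromene numbering of the target is used for all bicyclic compounds; in lactones 12 and 13 the ring oxygen takes position 7 and the exocyclic carbon on C8 is the future C7.
- Compounds 2, 4, 9, 10, 11 and 12 are racemic; their single stereocentre becomes trigonal in 13, so it needs no control.
- The enol ether of 13 is formulated as the E isomer (silyloxy towards C8a, methyl towards the ring oxygen), because the Z isomer would press methyl against C1–H and would place silicon next to the enolate oxygen freed in step 8.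
- The silyl enol ether is made last, from ketone 12, so that no labile silyl enol ether has to survive the assembly of the ring system.
- A silyl group, not the octanoyl group, sits on the C7 oxygen during step 8, because an enol octanoate would offer the catalyst a second, more reactive acyl group.
- The catalyst in step 8 is used as the enantiomer that delivers the drawn configuration, and the sense of induction must be determined by experiment to settle the choice.

Step 1
Reactants: 1 3-hydroxybutan-2-one (acetoin)
Product: 2 3-[(tert-butyldimethylsilyl)oxy]butan-2-one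
Conditions: TBSCl, imidazole, DMF, 0 °C → rt
Reagents that add atoms: tert-butyldimethylsilyl chloride, CC(C)(C)[Si](C)(C)Cl
Why: imidazole-promoted silylation of the secondary alcohol masks the hydroxyl against the acylketene of step 4, and the stereocentre is carried as the racemate because it is erased later.

Step 2
Reactants: 2 3-[(tert-butyldimethylsilyl)oxy]butan-2-one; 3 N,N-dimethylformamide dimethyl acetal
Product: 4 (E)-4-[(tert-butyldimethylsilyl)oxy]-1-(dimethylamino)pent-1-en-3-one
Conditions: neat, 100 °C, methanol distilled off
Reagents that add atoms: none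
Why: aminomethylenation of a methyl ketone with an amide acetal gives the E enaminone, and only the methyl group can condense because the silyloxy-bearing methine has a single hydrogen.

Step 3
Reactants: 5 Meldrum's acid (2,2-dimethyl-1,3-dioxane-4,6-dione); 6 octanoyl chloride
Product: 7 5-(1-hydroxyoctylidene)-2,2-dimethyl-1,3-dioxane-4,6-dione
Conditions: pyridine, CH2Cl2, 0 °C → rt; 1 M HCl work-up
Reagents that add atoms: none
Why: C-acylation of Meldrum's acid by an acid chloride with pyridine is the standard preparation of an acyl Meldrum's acid, the thermal precursor of an acylketene.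

Step 4
Reactants: 7 5-(1-hydroxyoctylidene)-2,2-dimethyl-1,3-dioxane-4,6-dione; 4 (E)-4-[(tert-butyldimethylsilyl)oxy]-1-(dimethylamino)pent-1-en-3-one
Product: 9 3-{2-[(tert-butyldimethylsilyl)oxy]propanoyl}-6-heptyl-4H-pyran-4-one, via octanoylketene 8 (not isolated)
Conditions: toluene, 100 °C
Reagents that add atoms: none
Why: thermolysis of 7 expels acetone and CO2 to give acylketene 8, whose ketene carbon is attacked by the enamine-type α-carbon of 4, after which the enol oxygen closes onto the iminium carbon and dimethylamine is eliminated, the acylketene–enamine route to γ-pyrones (formal [4+2] annulation) that places heptyl at C6 and the acyl group at C3.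

Step 5
Reactants: 9 3-{2-[(tert-butyldimethylsilyl)oxy]propanoyl}-6-heptyl-4H-pyran-4-one; 5 Meldrum's acid
Product: 10 5-(3-{2-[(tert-butyldimethylsilyl)oxy]propanoyl}-6-heptyl-4H-pyran-4-ylidene)-2,2-dimethyl-1,3-dioxane-4,6-dione
Conditions: Ac2O, 80 °C
Reagents that add atoms: none
Why: Knoevenagel condensation of a 4-pyranone carbonyl with Meldrum's acid in acetic anhydride runs through the 4-acetoxypyrylium ion and is driven by the pyrylium–enolate stabilisation of the ylidene product, which should also correct any reversible addition at the free C2 position.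

Step 6
Reactants: 10 5-(3-{2-[(tert-butyldimethylsilyl)oxy]propanoyl}-6-heptyl-4H-pyran-4-ylidene)-2,2-dimethyl-1,3-dioxane-4,6-dione
Product: 12 8-acetyl-3-heptyl-8H-pyrano[3,4-c]pyran-6-one, via keto acid 11 (not isolated)
Conditions: 2 M HCl, AcOH–H2O, 70 °C
Reagents that add atoms: water, O
Why: acid hydrolysis of the Meldrum's acid unit and decarboxylation give keto acid 11, whose carboxyl group closes onto the neighbouring ketone (enol lactonisation through the hydroxy lactone and the stabilised pyrano-pyrylium cation), and the silyl enol ether so formed is hydrolysed in the same medium, so that the intermediates converge on α-acyloxy ketone 12, whose new C8 stereocentre is racemic and is erased in step 7.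

Step 7
Reactants: 12 8-acetyl-3-heptyl-8H-pyrano[3,4-c]pyran-6-one
Product: 13 (E)-3-heptyl-8-[1-(triethylsilyloxy)ethylidene]-8H-pyrano[3,4-c]pyran-6-one
Conditions: TESOTf, Et3N, CH2Cl2, −78 → 0 °C
Reagents that add atoms: triethylsilyl trifluoromethanesulfonate, CC[Si](CC)(CC)OS(=O)(=O)C(F)(F)F
Why: soft enolisation of the ketone (silyl triflate and tertiary amine) towards the much more acidic C8–H gives the conjugated silyl dienol ether, and the E isomer is expected because it places the silyloxy group, not methyl, next to C8a and C1–H.

Step 8
Reactants: 13 (E)-3-heptyl-8-[1-(triethylsilyloxy)ethylidene]-8H-pyrano[3,4-c]pyran-6-one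
Product: 15 (7R)-3-heptyl-7-methyl-7-(triethylsilyloxy)-6H-isochromene-6,8(7H)-dione, via acyl-isothiouronium enolate 14 (not isolated)
Conditions: benzotetramisole [2-phenyl-2,3-dihydroimidazo[2,1-b][1,3]benzothiazole, C15H12N2S, 20 mol%, its enantiomer chosen for (7R)-15], toluene, 4 Å molecular sieves, rt
Reagents that add atoms: none
Why: Proposed new method: the isothiourea nitrogen should add to the lactone carbonyl C6 and expel the C8 enolate, so that zwitterion 14 holds an unsaturated acyl-isothiouronium on C4a and a fully substituted α-silyloxy enolate on C8a, and the enolate carbon (the future C7) then attacks C6, forming C6–C7 and releasing the catalyst; the closest known reaction type is the Steglich O-to-C acyl shift of enol esters and enol carbonates under chiral nucleophilic catalysis, which has not been shown for an enol lactone that re-closes to a carbocycle. Ring A closes in a 6-exo-trig mode (the enolate double bond lies inside the forming ring, the acyl C=O outside it). The C7 stereocentre is controlled by the catalyst: the phenyl group on its stereogenic carbon, held coplanar with the acyl group by the sulfur–oxygen contact, shields one face of C6, the enolate must twist out of the pyran plane to reach the open face, and the inside substituent of the E enolate (the silyloxy group) turns away from the catalyst, which on this model leads to 7R with the appropriate enantiomer of the catalyst. The step needs C-acylation to win over return to the lactone and over attack at silicon: the tether excludes crossover, the product is a non-enolisable 2,2-disubstituted 1,3-diketone that cannot re-enter the cycle, and the E geometry holds silicon trans to the liberated enolate oxygen so that it cannot migrate.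

Step 9
Reactants: 15 (7R)-3-heptyl-7-methyl-7-(triethylsilyloxy)-6H-isochromene-6,8(7H)-dione
Product: 16 (7R)-3-heptyl-7-hydroxy-7-methyl-6H-isochromene-6,8(7H)-dione
Conditions: HF·pyridine, THF, 0 °C → rt
Reagents that add atoms: none
Why: fluoride-mediated cleavage of the tertiary triethylsilyl ether under non-basic conditions avoids retro-Claisen and α-ketol pathways of the α-hydroxy-1,3-diketone and cannot touch C7, which bears no hydrogen.

Step 10
Reactants: 16 (7R)-3-heptyl-7-hydroxy-7-methyl-6H-isochromene-6,8(7H)-dione; 6 octanoyl chloride
Product: 17 (7R)-3-heptyl-7-methyl-6,8-dioxo-7,8-dihydro-6H-isochromen-7-yl octanoate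
Conditions: Et3N, 4-(dimethylamino)pyridine (cat.), CH2Cl2, 0 °C → rt
Reagents that add atoms: none
Why: esterification of the hindered tertiary alcohol through the acylpyridinium ion formed from the acid chloride and 4-(dimethylamino)pyridine (nucleophilic catalysis) forms only the O–acyl bond and leaves the C7 configuration untouched.

Compound list
1 | 3-hydroxybutan-2-one (acetoin, racemic) | CC(O)C(C)=O | starting material
2 | 3-[(tert-butyldimethylsilyl)oxy]butan-2-one (racemic) | CC(O[Si](C)(C)C(C)(C)C)C(C)=O | intermediate
3 | N,N-dimethylformamide dimethyl acetal | COC(OC)N(C)C | starting material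
4 | (E)-4-[(tert-butyldimethylsilyl)oxy]-1-(dimethylamino)pent-1-en-3-one (racemic) | CC(O[Si](C)(C)C(C)(C)C)C(=O)/C=C/N(C)C | intermediate
5 | Meldrum's acid (2,2-dimethyl-1,3-dioxane-4,6-dione) | CC1(C)OC(=O)CC(=O)O1 | starting material
6 | octanoyl chloride | CCCCCCCC(Cl)=O | starting material
7 | 5-(1-hydroxyoctylidene)-2,2-dimethyl-1,3-dioxane-4,6-dione (octanoyl Meldrum's acid, enol form) | CCCCCCCC(O)=C1C(=O)OC(C)(C)OC1=O | intermediate
8 | octanoylketene (dec-1-ene-1,3-dione), not isolated | CCCCCCCC(=O)C=C=O | intermediate
9 | 3-{2-[(tert-butyldimethylsilyl)oxy]propanoyl}-6-heptyl-4H-pyran-4-one (racemic) | CCCCCCCC1=CC(=O)C(C(=O)C(C)O[Si](C)(C)C(C)(C)C)=CO1 | intermediate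
10 | 5-(3-{2-[(tert-butyldimethylsilyl)oxy]propanoyl}-6-heptyl-4H-pyran-4-ylidene)-2,2-dimethyl-1,3-dioxane-4,6-dione (racemic) | CCCCCCCC1=CC(=C2C(=O)OC(C)(C)OC2=O)C(C(=O)C(C)O[Si](C)(C)C(C)(C)C)=CO1 | intermediate
11 | (Z)-2-(3-{2-[(tert-butyldimethylsilyl)oxy]propanoyl}-6-heptyl-4H-pyran-4-ylidene)acetic acid (racemic), not isolated | CCCCCCCC1=C/C(=C/C(O)=O)C(C(=O)C(C)O[Si](C)(C)C(C)(C)C)=CO1 | intermediate
12 | 8-acetyl-3-heptyl-8H-pyrano[3,4-c]pyran-6-one (racemic) | CCCCCCCC1=CC2=CC(=O)OC(C(C)=O)C2=CO1 | intermediate
13 | (E)-3-heptyl-8-[1-(triethylsilyloxy)ethylidene]-8H-pyrano[3,4-c]pyran-6-one | CCCCCCCC1=CC2=CC(=O)O/C(=C(\C)O[Si](CC)(CC)CC)C2=CO1 | intermediate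
14 | acyl-isothiouronium enolate from 13 and benzotetramisole (zwitterion, E enolate, acyl group Z on the pyranylidene, hand of the catalyst not drawn), not isolated | CCCCCCCC1=C/C(=C/C(=O)[N+]2=C3Sc4ccccc4N3CC2c2ccccc2)C(/C([O-])=C(/C)O[Si](CC)(CC)CC)=CO1 | intermediate
15 | (7R)-3-heptyl-7-methyl-7-(triethylsilyloxy)-6H-isochromene-6,8(7H)-dione | CC[Si](CC)(CC)O[C@]1(C)C(=O)C=C2C=C(CCCCCCC)OC=C2C1=O | intermediate
16 | (7R)-3-heptyl-7-hydroxy-7-methyl-6H-isochromene-6,8(7H)-dione | O[C@]1(C)C(=O)C=C2C=C(CCCCCCC)OC=C2C1=O | intermediate
17 | (7R)-3-heptyl-7-methyl-6,8-dioxo-7,8-dihydro-6H-isochromen-7-yl octanoate (CNP0155255.1) | CCCCCCCC(=O)O[C@]1(C)C(=O)C=C2C=C(CCCCCCC)OC=C2C1=O | target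

Total step count: 10. Longest linear sequence: 9 steps (steps 1, 2 and 4 to 10); step 3 is the side branch.

Steps most likely to fail

1. Step 8 (key step). The catalyst may not turn over, because the lactone carbonyl is a doubly vinylogous, weakly electrophilic acyl donor and the ketone enolate is a poor leaving group. The catalyst or adventitious nucleophiles may also attack silicon, and facial selectivity may be poor.

2. Step 5. Meldrum's acid may add at the unsubstituted C2 position of the acylpyranone (conjugate addition and ring opening) in place of condensation at the hindered C4 carbonyl, or the condensation may stall. The fallback sets out from 9 and separates activation from bond formation. O-Methylation with methyl trifluoromethanesulfonate in CH2Cl2 gives 3-{2-[(tert-butyldimethylsilyl)oxy]propanoyl}-6-heptyl-4-methoxypyrylium trifluoromethanesulfonate F1. At −20 °C with triethylamine, Meldrum's acid displaces methanol at C4 by addition–elimination, the established reaction of 4-alkoxypyrylium salts with CH-acids, and the route is rejoined at 10.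

3. Step 6. The pyranylidene acetic acid may lose its second carboxyl group before it lactonises, or ring B may be opened hydrolytically in hot aqueous acid. The fallback sets out from 10 and avoids water until the lactone is closed. Triethylamine in acetonitrile at 60 °C enolises the side-chain ketone, and the enol oxygen is acylated by the adjacent Meldrum's acid carbonyl with loss of acetone (as in the formation of coumarin-3-carboxylic acids from Meldrum's acid adducts), giving (E)-8-{1-[(tert-butyldimethylsilyl)oxy]ethylidene}-3-heptyl-6-oxo-8H-pyrano[3,4-c]pyran-5-carboxylic acid F2. Brief warming with acetic acid in dioxane decarboxylates this vinylogous malonic half-acid to (E)-8-{1-[(tert-butyldimethylsilyl)oxy]ethylidene}-3-heptyl-8H-pyrano[3,4-c]pyran-6-one F3. Dilute HCl in THF at rt hydrolyses the silyl enol ether, and the route is rejoined at 12.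

Further compounds
F1 | step 5 | 3-{2-[(tert-butyldimethylsilyl)oxy]propanoyl}-6-heptyl-4-methoxypyrylium trifluoromethanesulfonate (racemic) | CCCCCCCc1cc(OC)c(c[o+]1)C(=O)C(C)O[Si](C)(C)C(C)(C)C.[O-]S(=O)(=O)C(F)(F)F
F2 | step 6 | (E)-8-{1-[(tert-butyldimethylsilyl)oxy]ethylidene}-3-heptyl-6-oxo-8H-pyrano[3,4-c]pyran-5-carboxylic acid | CCCCCCCC1=CC2=C(C(O)=O)C(=O)O/C(=C(\C)O[Si](C)(C)C(C)(C)C)C2=CO1
F3 | step 6 | (E)-8-{1-[(tert-butyldimethylsilyl)oxy]ethylidene}-3-heptyl-8H-pyrano[3,4-c]pyran-6-one | CCCCCCCC1=CC2=CC(=O)O/C(=C(\C)O[Si](C)(C)C(C)(C)C)C2=CO1
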